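**Plan**

- Locants (decalin): ring A = C1–C5 and C10 (C3 carries the ester oxygen, C4 and C5 the methyls); ring B = C5–C10 (C7 isopropylidene, C8 ketone, C9 enol OH, C10 sp2).
- The retrosynthesis cuts, in order: the C3–O acyl bond (side-chain acid 22 is made separately); then the ring bonds C10–C5 and C3–C4 together; then C7–C8 (vinyllithium plus Weinreb amide) and C6–C7 (carbenoid alkylation).
- Enabling feature: the oxygen-bearing C3 and the fusion carbon C10 are 1,4-related through C2–C1, like C2/C5 of a furan, and C10 is sp2 next to the oxygenated C9/C8. A furan oxygen can therefore bridge C3 and C10 and later leave C10 by β-elimination toward C9 while staying on C3. C4/C5 with their cis methyls are the two carbons of an (E)-2-methylbut-2-enyl alkene.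
- Forward: one intramolecular furan Diels–Alder reaction closes ring A (as a 7-oxanorbornene) and ring B (tether C6–C9) from an open-chain furyl ketone; hydrogenation, E1cB opening of the oxygen bridge, esterification and desilylation finish the route.
- Stereochemistry: a temporary (S)-silyloxy stereocenter at C9 (asymmetric transfer hydrogenation) selects the furan face and is then erased; the E alkene gives the cis C4/C5 methyls and the exo mode puts C3–O trans to the C4 methyl; the Z side-chain alkene comes from syn carbocupration, the angelate from angelic acid.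

Key step: step 6

Assumption: the (R,R)-configured transfer-hydrogenation catalyst is assigned to the (S)-carbinol by the usual aryl ketone model (furyl in the aryl position), and 5, 6 and 14 are taken as catalogue compounds.

**Route**

Step 1
Reactants: 1 ethyl 2-(furan-2-yl)-2-oxoacetate
Product: 2 ethyl (2S)-2-(furan-2-yl)-2-hydroxyacetate
Conditions: RuCl[(R,R)-TsDPEN](p-cymene) (1 mol%), HCO2H/Et3N (5:2), DMF, 25 °C
Reagents that add atoms: none
Why: Noyori-type asymmetric transfer hydrogenation of an aryl α-keto ester, in which the furyl group should take the aryl position of the CH/π-controlled transition state so that hydride reaches the face giving the (S)-carbinol, the future temporary stereocenter C9.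

Step 2
Reactants: 2 ethyl (2S)-2-(furan-2-yl)-2-hydroxyacetate
Product: 3 ethyl (2S)-2-[(tert-butyldimethylsilyl)oxy]-2-(furan-2-yl)acetate
Conditions: TBSCl, imidazole, DMF, 25 °C
Reagents that add atoms: tert-butyldimethylsilyl chloride, CC(C)(C)[Si](C)(C)Cl
Why: Standard silylation of a secondary alcohol under non-epimerising conditions; the bulky silyl ether later acts as the stereodirecting group and ends as the enol protecting group of the diosphenol.

Step 3
Reactants: 3 ethyl (2S)-2-[(tert-butyldimethylsilyl)oxy]-2-(furan-2-yl)acetate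
Product: 4 (2S)-2-[(tert-butyldimethylsilyl)oxy]-2-(furan-2-yl)-N-methoxy-N-methylacetamide
Conditions: MeNH(OMe)·HCl, iPrMgCl, THF, −20 °C
Reagents that add atoms: N,O-dimethylhydroxylamine hydrochloride, CNOC.Cl
Why: Weinreb amidation of an ester by the chloromagnesium amide at low temperature, which should proceed faster than deprotonation at the silyloxy-bearing carbon and so keep its configuration.

Step 4
Reactants: 5 1,1-dibromo-2-methylprop-1-ene; 6 (E)-1-bromo-2-methylbut-2-ene
Product: 8 (5E)-3-bromo-2,5-dimethylhepta-2,5-diene, via 1-bromo-1-lithio-2-methylprop-1-ene 7 (not isolated)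
Conditions: n-BuLi, THF/Et2O, −105 °C; then 6, DMPU, −105 → −78 °C
Reagents that add atoms: none
Why: Bromine–lithium exchange on the gem-dibromoalkene gives the α-bromovinyllithium carbenoid, which is configurationally irrelevant and stable at this temperature, and its SN2 alkylation at the primary allylic carbon of 6 forms C6–C7 with the E alkene untouched.

Step 5
Reactants: 8 (5E)-3-bromo-2,5-dimethylhepta-2,5-diene; 4 (2S)-2-[(tert-butyldimethylsilyl)oxy]-2-(furan-2-yl)-N-methoxy-N-methylacetamide
Product: 10 (1S,5E)-1-[(tert-butyldimethylsilyl)oxy]-1-(furan-2-yl)-5-methyl-3-(propan-2-ylidene)hept-5-en-2-one, via (5E)-2,5-dimethylhepta-2,5-dien-3-yllithium 9 (not isolated)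
Conditions: 8, t-BuLi (2 equiv), Et2O, −78 °C; then 4, THF, −78 → −20 °C; H2O
Reagents that add atoms: none
Why: Bromine–lithium exchange followed by Weinreb ketone synthesis, in which the chelated tetrahedral intermediate prevents over-addition, forms C7–C8 and delivers the complete open-chain cycloaddition precursor with the isopropylidene group already in place.

Step 6
Reactants: 10 (1S,5E)-1-[(tert-butyldimethylsilyl)oxy]-1-(furan-2-yl)-5-methyl-3-(propan-2-ylidene)hept-5-en-2-one
Product: 11 (3R,4R,5R,9S,10S)-9-[(tert-butyldimethylsilyl)oxy]-3,10-epoxyeremophila-1,7(11)-dien-8-one (oxygen bridging C3 and C10, ring B fused exo, C4 and C5 methyls both endo)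
Conditions: CH2Cl2 (0.05 M), 15 kbar, 25 °C, 72 h; used at once in step 7
Reagents that add atoms: none
Why: A concerted, suprafacial [4+2] cycloaddition between the furan diene (C10=C1–C2=C3, oxygen between C3 and C10) and the tethered (E)-alkene C4=C5 forms C10–C5 and C3–C4 at once; the closest known reaction type is the pressure-promoted intramolecular Diels–Alder reaction of furans with unactivated alkenes on a four-atom tether. Ring A closes as the cycloaddition ring (a 7-oxabicyclo[2.2.1]heptene whose oxygen spans C3 and C10) and ring B closes as the six-membered tether ring C5–C6–C7–C8–C9–C10, fused on the exo face because a four-atom tether with two sp2 atoms spans C10 and C5 comfortably only when it lies syn to the oxygen bridge. C4 and C5 get their cis methyls (both endo) from the E geometry of the alkene, C3 and C10 are fixed by the bridge, and the exo mode places the C3 oxygen trans to the C4 methyl and cis to C6. The absolute sense comes from the (S)-configured C9: its silyloxy group takes the equatorial site of the forming ring B, because the axial site is syn-axial to the C5 methyl, so one furan face is used and the 3R,4R,5R series should result. The step needs a favourable position of the cycloaddition equilibrium together with exo and facial selectivity: 15 kbar exploits the negative volumes of activation and reaction, the Z methyl of the isopropylidene group forces C9 and C6 onto the same side of the twisted enone (allylic strain) so that the reacting ends are held close, and the tetrasubstituted enone cannot reach the furan through its two-atom link. The adduct is kept at or below room temperature and hydrogenated directly, which closes the cycloreversion path.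

Step 7
Reactants: 11 (3R,4R,5R,9S,10S)-9-[(tert-butyldimethylsilyl)oxy]-3,10-epoxyeremophila-1,7(11)-dien-8-one
Product: 12 (3R,4R,5R,9S,10S)-9-[(tert-butyldimethylsilyl)oxy]-3,10-epoxyeremophil-7(11)-en-8-one
Conditions: H2 (1 atm), 5% Pd/C, EtOAc, 0 °C
Reagents that add atoms: none
Why: Catalytic hydrogenation of the strained C1=C2 alkene of the oxanorbornene should be far faster than reduction of the twisted tetrasubstituted enone, and it makes the bicycle unable to revert to the furan.

Step 8
Reactants: 12 (3R,4R,5R,9S,10S)-9-[(tert-butyldimethylsilyl)oxy]-3,10-epoxyeremophil-7(11)-en-8-one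
Product: 13 (3R,4R,5R)-9-[(tert-butyldimethylsilyl)oxy]-3-hydroxyeremophila-7(11),9-dien-8-one
Conditions: LiN(SiMe3)2, THF, −78 → 0 °C; then AcOH
Reagents that add atoms: none
Why: E1cB opening of the oxygen bridge: the axial C9–H, α to the C8 ketone and anti-periplanar to C10–O, is removed and the bridging oxygen is expelled from C10 with relief of bicyclic strain, which creates C9=C10 as the silyl enol ether of the diosphenol, frees the C3 hydroxyl with its configuration intact and erases the auxiliary centers C9 and C10.

Step 9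
Reactants: 14 tert-butyldimethyl(prop-2-yn-1-yloxy)silane
Product: 16 tert-butyl 4-[(tert-butyldimethylsilyl)oxy]but-2-ynoate, via lithium acetylide 15 (not isolated)
Conditions: n-BuLi, THF, −78 °C; then Boc2O, −78 → 0 °C
Reagents that add atoms: di-tert-butyl dicarbonate, CC(C)(C)OC(=O)OC(=O)OC(C)(C)C
Why: Acylation of a lithium acetylide with the dicarbonate is a standard route to tert-butyl ynoates and installs an ester that can later be cleaved by acid in the presence of the other esters.

Step 10
Reactants: 16 tert-butyl 4-[(tert-butyldimethylsilyl)oxy]but-2-ynoate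
Product: 17 tert-butyl (2Z)-4-[(tert-butyldimethylsilyl)oxy]-3-methylbut-2-enoate
Conditions: MeLi, CuI, THF, −78 °C; then 16; MeOH at −78 °C
Reagents that add atoms: lithium dimethylcuprate, [Li+].C[Cu-]C
Why: Syn carbocupration (conjugate addition of a Gilman cuprate to an ynoate) with protonation at low temperature places the new methyl cis to the new hydrogen, so the silyloxymethyl group and the ester end up cis (Z).

Step 11
Reactants: 17 tert-butyl (2Z)-4-[(tert-butyldimethylsilyl)oxy]-3-methylbut-2-enoate
Product: 18 tert-butyl (2Z)-4-hydroxy-3-methylbut-2-enoate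
Conditions: HF·pyridine, pyridine, THF, 0 °C
Reagents that add atoms: none
Why: Fluoride-mediated desilylation under buffered, non-basic conditions avoids an alkoxide, so that the cis hydroxy tert-butyl ester should survive without closing to the butenolide.

Step 12
Reactants: 18 tert-butyl (2Z)-4-hydroxy-3-methylbut-2-enoate; 19 angelic acid [(2Z)-2-methylbut-2-enoic acid]
Product: 21 tert-butyl (2Z)-3-methyl-4-{[(2Z)-2-methylbut-2-enoyl]oxy}but-2-enoate, via angelic 2,4,6-trichlorobenzoic anhydride 20 (not isolated)
Conditions: 19, 2,4,6-trichlorobenzoyl chloride, Et3N, toluene, 25 °C; then 18, DMAP (0.2 equiv), 0 °C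
Reagents that add atoms: none
Why: Yamaguchi esterification of a primary allylic alcohol through the mixed anhydride at low temperature is the established way to make angelates without isomerisation to the tiglate.

Step 13
Reactants: 21 tert-butyl (2Z)-3-methyl-4-{[(2Z)-2-methylbut-2-enoyl]oxy}but-2-enoate
Product: 22 (2Z)-3-methyl-4-{[(2Z)-2-methylbut-2-enoyl]oxy}but-2-enoic acid
Conditions: CF3CO2H, CH2Cl2, 0 → 25 °C
Reagents that add atoms: none
Why: Acidolysis of the tert-butyl ester (loss of isobutene by an E1 path) frees the acid while both conjugated esters and both Z alkenes remain, and the acylated oxygen cannot lactonise.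

Step 14
Reactants: 13 (3R,4R,5R)-9-[(tert-butyldimethylsilyl)oxy]-3-hydroxyeremophila-7(11),9-dien-8-one; 22 (2Z)-3-methyl-4-{[(2Z)-2-methylbut-2-enoyl]oxy}but-2-enoic acid
Product: 24 (3R,4R,5R)-9-[(tert-butyldimethylsilyl)oxy]-3-{[(2Z)-3-methyl-4-{[(2Z)-2-methylbut-2-enoyl]oxy}but-2-enoyl]oxy}eremophila-7(11),9-dien-8-one, via mixed 2,4,6-trichlorobenzoic anhydride 23 (not isolated)
Conditions: 22, 2,4,6-trichlorobenzoyl chloride, Et3N, toluene, 0 °C; then 13, DMAP, 0 → 25 °C
Reagents that add atoms: none
Why: Yamaguchi esterification of the equatorial secondary C3 alcohol, the only free hydroxyl because the diosphenol oxygen is still silylated, joins the two fragments with retention at C3.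

Step 15
Reactants: 24 (3R,4R,5R)-9-[(tert-butyldimethylsilyl)oxy]-3-{[(2Z)-3-methyl-4-{[(2Z)-2-methylbut-2-enoyl]oxy}but-2-enoyl]oxy}eremophila-7(11),9-dien-8-one
Product: 25 (3R,4R,5R)-9-hydroxy-3-{[(2Z)-3-methyl-4-{[(2Z)-2-methylbut-2-enoyl]oxy}but-2-enoyl]oxy}eremophila-7(11),9-dien-8-one (target, CNP0228871.1)
Conditions: HF·pyridine, pyridine, THF, 0 °C
Reagents that add atoms: none
Why: Fluoride cleavage of the labile enol silyl ether under buffered conditions should release the diosphenol (the C9 enol of the 8,9-dione, the only tautomer available once C7 is fully substituted) without touching the esters.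

**Compound list**

1 | ethyl 2-(furan-2-yl)-2-oxoacetate | CCOC(=O)C(=O)c1ccco1 | starting material
2 | ethyl (2S)-2-(furan-2-yl)-2-hydroxyacetate | CCOC(=O)[C@@H](O)c1ccco1 | intermediate
3 | ethyl (2S)-2-[(tert-butyldimethylsilyl)oxy]-2-(furan-2-yl)acetate | CCOC(=O)[C@@H](O[Si](C)(C)C(C)(C)C)c1ccco1 | intermediate
4 | (2S)-2-[(tert-butyldimethylsilyl)oxy]-2-(furan-2-yl)-N-methoxy-N-methylacetamide | CON(C)C(=O)[C@@H](O[Si](C)(C)C(C)(C)C)c1ccco1 | intermediate
5 | 1,1-dibromo-2-methylprop-1-ene | CC(C)=C(Br)Br | starting material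
6 | (E)-1-bromo-2-methylbut-2-ene | C/C=C(\C)CBr | starting material
7 | 1-bromo-1-lithio-2-methylprop-1-ene (not isolated) | CC(C)=C([Li])Br | intermediate
8 | (5E)-3-bromo-2,5-dimethylhepta-2,5-diene | C/C=C(\C)CC(Br)=C(C)C | intermediate
9 | (5E)-2,5-dimethylhepta-2,5-dien-3-yllithium (not isolated) | C/C=C(\C)CC([Li])=C(C)C | intermediate
10 | (1S,5E)-1-[(tert-butyldimethylsilyl)oxy]-1-(furan-2-yl)-5-methyl-3-(propan-2-ylidene)hept-5-en-2-one | C/C=C(\C)CC(=C(C)C)C(=O)[C@@H](O[Si](C)(C)C(C)(C)C)c1ccco1 | intermediate
11 | (3R,4R,5R,9S,10S)-9-[(tert-butyldimethylsilyl)oxy]-3,10-epoxyeremophila-1,7(11)-dien-8-one | C[C@H]1[C@H]2C=C[C@@]3(O2)[C@H](O[Si](C)(C)C(C)(C)C)C(=O)C(=C(C)C)C[C@]13C | intermediate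
12 | (3R,4R,5R,9S,10S)-9-[(tert-butyldimethylsilyl)oxy]-3,10-epoxyeremophil-7(11)-en-8-one | C[C@H]1[C@H]2CC[C@@]3(O2)[C@H](O[Si](C)(C)C(C)(C)C)C(=O)C(=C(C)C)C[C@]13C | intermediate
13 | (3R,4R,5R)-9-[(tert-butyldimethylsilyl)oxy]-3-hydroxyeremophila-7(11),9-dien-8-one | C[C@H]1[C@H](O)CCC2=C(O[Si](C)(C)C(C)(C)C)C(=O)C(=C(C)C)C[C@]12C | intermediate
14 | tert-butyldimethyl(prop-2-yn-1-yloxy)silane | C#CCO[Si](C)(C)C(C)(C)C | starting material
15 | lithium acetylide of 14 (not isolated) | [Li]C#CCO[Si](C)(C)C(C)(C)C | intermediate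
16 | tert-butyl 4-[(tert-butyldimethylsilyl)oxy]but-2-ynoate | CC(C)(C)OC(=O)C#CCO[Si](C)(C)C(C)(C)C | intermediate
17 | tert-butyl (2Z)-4-[(tert-butyldimethylsilyl)oxy]-3-methylbut-2-enoate | CC(C)(C)OC(=O)/C=C(C)\CO[Si](C)(C)C(C)(C)C | intermediate
18 | tert-butyl (2Z)-4-hydroxy-3-methylbut-2-enoate | CC(C)(C)OC(=O)/C=C(C)\CO | intermediate
19 | angelic acid, (2Z)-2-methylbut-2-enoic acid | C/C=C(/C)C(=O)O | starting material
20 | angelic 2,4,6-trichlorobenzoic anhydride (not isolated) | C/C=C(/C)C(=O)OC(=O)c1c(Cl)cc(Cl)cc1Cl | intermediate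
21 | tert-butyl (2Z)-3-methyl-4-{[(2Z)-2-methylbut-2-enoyl]oxy}but-2-enoate | C/C=C(/C)C(=O)OC/C(C)=C\C(=O)OC(C)(C)C | intermediate
22 | (2Z)-3-methyl-4-{[(2Z)-2-methylbut-2-enoyl]oxy}but-2-enoic acid | C/C=C(/C)C(=O)OC/C(C)=C\C(=O)O | intermediate
23 | mixed anhydride of 22 with 2,4,6-trichlorobenzoic acid (not isolated) | C/C=C(/C)C(=O)OC/C(C)=C\C(=O)OC(=O)c1c(Cl)cc(Cl)cc1Cl | intermediate
24 | (3R,4R,5R)-9-[(tert-butyldimethylsilyl)oxy]-3-{[(2Z)-3-methyl-4-{[(2Z)-2-methylbut-2-enoyl]oxy}but-2-enoyl]oxy}eremophila-7(11),9-dien-8-one | C/C=C(/C)C(=O)OC/C(C)=C\C(=O)O[C@@H]1CCC2=C(O[Si](C)(C)C(C)(C)C)C(=O)C(=C(C)C)C[C@]2(C)[C@H]1C | intermediate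
25 | (3R,4R,5R)-9-hydroxy-3-{[(2Z)-3-methyl-4-{[(2Z)-2-methylbut-2-enoyl]oxy}but-2-enoyl]oxy}eremophila-7(11),9-dien-8-one | C/C=C(/C)C(=O)OC/C(C)=C\C(=O)O[C@@H]1CCC2=C(O)C(=O)C(=C(C)C)C[C@]2(C)[C@H]1C | target

**Step count and risks**

Total step count: 15. Longest linear sequence: 9 steps (1, 2, 3, 5, 6, 7, 8, 14, 15).

Step 6 (most likely to fail). The cycloaddition equilibrium of a furan with an unactivated trisubstituted alkene may lie on the open side, the adduct may revert during handling, and face selection by C9 may be incomplete. The fallback makes the dienophile an allene, whose cycloaddition is driven by release of cumulene strain and should not revert; C4 is then set in the hydrogenation. It sets out from 5 (and uses 4) and comes back at 12. Carbenoid 7, made from 5 as in step 4, is alkylated with 1,4-dichlorobut-2-yne to give 5-bromo-1-chloro-6-methylhept-5-en-2-yne F1. Anti-SN2′ substitution with MeMgBr and CuBr·SMe2 gives the allene 5-bromo-3,6-dimethylhepta-1,2,5-triene F2. Exchange with t-BuLi gives 3,6-dimethylhepta-1,2,5-trien-5-yllithium F3, which is acylated by 4 to the allenyl ketone (1S)-1-[(tert-butyldimethylsilyl)oxy]-1-(furan-2-yl)-5-methyl-3-(propan-2-ylidene)hepta-5,6-dien-2-one F4. Heating in toluene at 110 °C should give the exo-fused 4-methylidene cycloadduct (3R,5R,9S,10S)-9-[(tert-butyldimethylsilyl)oxy]-3,10-epoxyeremophila-1,4(15),7(11)-trien-8-one F5. Hydrogenation over Pd/C saturates C1=C2 and adds hydrogen to the methylidene from the open exo face, which places the C4 methyl endo and gives 12.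

Step 5. The hindered, strongly basic vinyllithium may deprotonate the amide at the silyloxy-bearing carbon (α to the carbonyl and to the furan) instead of adding, which erodes the C9 configuration and returns amide. The fallback replaces acylation by addition to an aldehyde followed by oxidation; it sets out from 4 (with 9) and comes back at 10. Reduction of 4 with i-Bu2AlH at −78 °C gives (2S)-2-[(tert-butyldimethylsilyl)oxy]-2-(furan-2-yl)acetaldehyde F6, to which 9 adds faster than it enolises, giving the allylic alcohol (5E)-1-[(tert-butyldimethylsilyl)oxy]-1-(furan-2-yl)-5-methyl-3-(propan-2-ylidene)hept-5-en-2-ol F7 as a mixture of carbinol epimers. Oxidation with Dess–Martin periodinane converges both epimers on 10.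

Step 14. γ-Deprotonation of the activated (Z)-enoyl donor to a vinylketene may scramble the Z geometry, and acylation of the C3 alcohol next to the C4 methyl may be slow. The fallback forms the ester with inversion from the C3 epimer, so that the acid reacts only as a carboxylate nucleophile; it sets out from 13 and comes back at 24. Oxidation of 13 with Dess–Martin periodinane gives (4R,5R)-9-[(tert-butyldimethylsilyl)oxy]eremophila-7(11),9-diene-3,8-dione F8. Reduction with LiBH(s-Bu)3 at −78 °C, from the face away from the axial C5 methyl and sparing the hindered dienone, should give the axial alcohol (3S,4R,5R)-9-[(tert-butyldimethylsilyl)oxy]-3-hydroxyeremophila-7(11),9-dien-8-one F9. Mitsunobu esterification of F9 with 22 (PPh3, diisopropyl azodicarboxylate) inverts C3 and gives 24.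

**Further compounds**

F1 | step 6 | 5-bromo-1-chloro-6-methylhept-5-en-2-yne | CC(C)=C(Br)CC#CCCl
F2 | step 6 | 5-bromo-3,6-dimethylhepta-1,2,5-triene | C=C=C(C)CC(Br)=C(C)C
F3 | step 6 | 3,6-dimethylhepta-1,2,5-trien-5-yllithium (not isolated) | C=C=C(C)CC([Li])=C(C)C
F4 | step 6 | (1S)-1-[(tert-butyldimethylsilyl)oxy]-1-(furan-2-yl)-5-methyl-3-(propan-2-ylidene)hepta-5,6-dien-2-one | C=C=C(C)CC(=C(C)C)C(=O)[C@@H](O[Si](C)(C)C(C)(C)C)c1ccco1
F5 | step 6 | (3R,5R,9S,10S)-9-[(tert-butyldimethylsilyl)oxy]-3,10-epoxyeremophila-1,4(15),7(11)-trien-8-one | C=C1[C@H]2C=C[C@@]3(O2)[C@H](O[Si](C)(C)C(C)(C)C)C(=O)C(=C(C)C)C[C@]13C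
F6 | step 5 | (2S)-2-[(tert-butyldimethylsilyl)oxy]-2-(furan-2-yl)acetaldehyde | O=C[C@@H](O[Si](C)(C)C(C)(C)C)c1ccco1
F7 | step 5 | (5E)-1-[(tert-butyldimethylsilyl)oxy]-1-(furan-2-yl)-5-methyl-3-(propan-2-ylidene)hept-5-en-2-ol (silyloxy carbon as in 10, both carbinol epimers) | C/C=C(\C)CC(=C(C)C)C(O)[C@@H](O[Si](C)(C)C(C)(C)C)c1ccco1
F8 | step 14 | (4R,5R)-9-[(tert-butyldimethylsilyl)oxy]eremophila-7(11),9-diene-3,8-dione | C[C@H]1C(=O)CCC2=C(O[Si](C)(C)C(C)(C)C)C(=O)C(=C(C)C)C[C@]12C
F9 | step 14 | (3S,4R,5R)-9-[(tert-butyldimethylsilyl)oxy]-3-hydroxyeremophila-7(11),9-dien-8-one | C[C@H]1[C@@H](O)CCC2=C(O[Si](C)(C)C(C)(C)C)C(=O)C(=C(C)C)C[C@]12C
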